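**Retrosynthetic overview**
1. The target is (3R,3aS,6R,6aS)-3,6-bis(3,4-dimethoxyphenyl)-3,4,6,6a-tetrahydro-1H-furo[3,4-c]furan-3a-ol. Ring A is C1–O2–C3–C3a–C6a and ring B is C3a–C4–O5–C6–C6a.
2. Ring A is disconnected last. The O2–C3 bond and the C3a–O bond are cut together, which leads back to a ring B alcohol with an exocyclic C3a=C3 arylidene bond and a free C1H2OH arm on C6a. In the forward sense this is a hydroxyl-directed epoxidation, benzylic ionisation and ring closure in one flask.
3. Enabling feature: on ring B the oxygen on C3a and the C1 arm on C6a are cis. The C1 hydroxyl can therefore first steer that oxygen onto C3a and then become O2 of ring A. C3 bears a 3,4-dimethoxyphenyl group that carries the cation, so the trans closure needs no backside trajectory.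
4. Ring B is made by forming the C6a–C3a bond in a titanocene-catalysed radical 5-exo-dig closure of an open-chain epoxy propargyl ether. O5–C4 comes from a Williamson etherification and the C3–aryl bond from a Sonogashira coupling.
5. Stereochemical relay: C6 is set by a Sharpless kinetic resolution. C6 then sets C6a (step 5), C6a sets C3a, and the closure sets C3 (step 6). Ring B is formed first, ring A second.

Key step: step 6

Assumption: the SMILES is read literally. Its descriptors 3R,3aS,6R,6aS place 3a-OH and 6a-H on opposite faces, so the bicycle is trans-fused with both aryl groups pseudo-equatorial. The route is built for this isomer and avoids Brønsted acid once ring A is closed.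

**Step 1**
Reactants: 1 3,4-dimethoxybenzaldehyde; 2 vinylmagnesium bromide
Product: 3 rac-1-(3,4-dimethoxyphenyl)prop-2-en-1-ol
Conditions: THF, 0 °C; then sat. aq. NH4Cl
Reagents that add atoms: none
Why: Grignard 1,2-addition of a vinyl nucleophile to an aromatic aldehyde gives the racemic allylic alcohol, and no stereocontrol is needed because step 2 resolves it.

**Step 2**
Reactants: 3 rac-1-(3,4-dimethoxyphenyl)prop-2-en-1-ol
Product: 4 (S)-(3,4-dimethoxyphenyl)[(R)-oxiran-2-yl]methanol
Conditions: Ti(OiPr)4 (0.15 equiv), L-(+)-DIPT (0.2 equiv), TBHP (0.45 equiv, decane), 4 Å MS, CH2Cl2, −20 °C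
Reagents that add atoms: tert-butyl hydroperoxide, CC(C)(C)OO
Why: In the Sharpless kinetic resolution with L-(+)-DIPT the R carbinol is the fast-reacting enantiomer and is epoxidised to the erythro epoxy alcohol, while the S alcohol stays behind and is removed by chromatography; this catalytic step sets the future C6, and the oxirane centre is erased in step 5.

**Step 3**
Reactants: 4 (S)-(3,4-dimethoxyphenyl)[(R)-oxiran-2-yl]methanol; 5 3-bromoprop-1-yne
Product: 6 (R)-2-[(S)-(3,4-dimethoxyphenyl)(prop-2-yn-1-yloxy)methyl]oxirane
Conditions: NaH added to 4 + 5, Bu4NI (cat.), THF, 0 °C to rt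
Reagents that add atoms: none
Why: This is a Williamson ether synthesis with a reactive propargylic bromide, and in aprotic THF with the bromide present from the start O-alkylation should outrun Payne rearrangement without touching a stereocentre.

**Step 4**
Reactants: 6 (R)-2-[(S)-(3,4-dimethoxyphenyl)(prop-2-yn-1-yloxy)methyl]oxirane; 7 4-iodo-1,2-dimethoxybenzene
Product: 8 (R)-2-[(S)-(3,4-dimethoxyphenyl){[3-(3,4-dimethoxyphenyl)prop-2-yn-1-yl]oxy}methyl]oxirane
Conditions: PdCl2(PPh3)2 (2 mol %), CuI (4 mol %), Et3N, THF, rt
Reagents that add atoms: none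
Why: Sonogashira coupling of a terminal alkyne with an aryl iodide runs at room temperature with a tertiary amine, conditions that leave the oxirane and the benzylic ether untouched.

**Step 5**
Reactants: 8 (R)-2-[(S)-(3,4-dimethoxyphenyl){[3-(3,4-dimethoxyphenyl)prop-2-yn-1-yl]oxy}methyl]oxirane
Product: 9 [(2R,3S,4E)-4-(3,4-dimethoxybenzylidene)-2-(3,4-dimethoxyphenyl)tetrahydrofuran-3-yl]methanol
Conditions: Cp2TiCl2 (20 mol %), Mn dust, 2,4,6-collidine·HCl, THF, rt, slow addition of 8
Reagents that add atoms: none
Why: In the Nugent–RajanBabu epoxide opening in its catalytic form, trivalent titanium (Cp2TiCl) opens the oxirane to the secondary β-titanoxy radical at the future C6a, which closes ring B by 5-exo-dig attack on the aryl alkyne through a chair-like transition state with the C6 aryl group pseudo-equatorial, so that the CH2O[Ti] arm ends trans to it (C6a relayed from C6); the linear α-aryl vinyl radical is then reduced and protonated from the open C4H2 side (hence E is drawn), and this geometry does not matter in step 6.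

**Step 6**
Reactants: 9 [(2R,3S,4E)-4-(3,4-dimethoxybenzylidene)-2-(3,4-dimethoxyphenyl)tetrahydrofuran-3-yl]methanol
Product: 11 (3R,3aS,6R,6aS)-3,6-bis(3,4-dimethoxyphenyl)-3,4,6,6a-tetrahydro-1H-furo[3,4-c]furan-3a-ol, via spiro-oxirane 10 (not isolated)
Conditions: VO(acac)2 (5 mol %), TBHP (1.1 equiv, anhydrous, decane), 4 Å MS, CH2Cl2 (0.01 M), 0 °C to rt; then Me2S, Et3N; base-washed silica
Reagents that add atoms: tert-butyl hydroperoxide, CC(C)(C)OO
Why: Proposed new method: the C1 hydroxyl of 9 binds the pentavalent vanadium tert-butylperoxide and hands its oxygen to the alkene face on its own side (10, C3a–O cis to the CH2OH arm); the vanadium-activated oxirane of this electron-rich styrene type then ionises at C3, the C3a–C3 bond turns by about a quarter, and the same hydroxyl oxygen captures the cation while its proton ends on the 3a-oxygen. The closest known reaction types are the hydroxyl-directed VO(acac)2/TBHP epoxidation of homoallylic alcohols and the ready 5-endo cyclisation of 4-aryl-3,4-epoxybutan-1-ols to 2-aryl-3-hydroxytetrahydrofurans; what is new is their union in one flask and a closure that ends in a trans-fused bicycle, for which concerted backside attack is out of reach and the cation path is required. Ring A closes formally 5-endo-tet at the oxirane, in effect 5-exo-trig on the quinoid resonance form of the cation, and the oxirane strain set free (roughly 27 kcal/mol) outweighs the extra strain of a trans-bicyclo[3.3.0]octane frame (roughly 6 to 8 kcal/mol). C3a is controlled by the directing C1 hydroxyl, whose face was fixed by C6a, and C3 by the closure transition state, which keeps the aryl group pseudo-equatorial and away from the axial H-6a, so that either alkene isomer of 9 and either C3 epimer of 10 should converge on 3R. The step needs oxygen transfer to the more crowded alkene face, which is secured because this catalyst epoxidises unbound alkene far more slowly than its own alkoxide, and it needs ring closure to outrun semipinacol ring enlargement and capture by TBHP, which is helped by both oxygens sitting on one vanadium centre, by high dilution and by only a slight excess of anhydrous TBHP.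

**Compound list**
1 | 3,4-dimethoxybenzaldehyde | COc1ccc(C=O)cc1OC | starting material
2 | vinylmagnesium bromide | C=C[Mg]Br | starting material
3 | rac-1-(3,4-dimethoxyphenyl)prop-2-en-1-ol | COc1ccc(C(O)C=C)cc1OC | intermediate
4 | (S)-(3,4-dimethoxyphenyl)[(R)-oxiran-2-yl]methanol | COc1ccc([C@H](O)[C@H]2CO2)cc1OC | intermediate
5 | 3-bromoprop-1-yne | C#CCBr | starting material
6 | (R)-2-[(S)-(3,4-dimethoxyphenyl)(prop-2-yn-1-yloxy)methyl]oxirane | COc1ccc([C@H](OCC#C)[C@H]2CO2)cc1OC | intermediate
7 | 4-iodo-1,2-dimethoxybenzene | COc1ccc(I)cc1OC | starting material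
8 | (R)-2-[(S)-(3,4-dimethoxyphenyl){[3-(3,4-dimethoxyphenyl)prop-2-yn-1-yl]oxy}methyl]oxirane | COc1ccc([C@H](OCC#Cc3ccc(OC)c(OC)c3)[C@H]2CO2)cc1OC | intermediate
9 | [(2R,3S,4E)-4-(3,4-dimethoxybenzylidene)-2-(3,4-dimethoxyphenyl)tetrahydrofuran-3-yl]methanol | COc1ccc(/C=C2/CO[C@@H](c3ccc(OC)c(OC)c3)[C@@H]2CO)cc1OC | intermediate
10 | [(2S,3S,6R,7S)-2,6-bis(3,4-dimethoxyphenyl)-1,5-dioxaspiro[2.4]heptan-7-yl]methanol (oxirane oxygen on the CH2OH face of ring B) | COc1ccc([C@@H]2O[C@@]23CO[C@@H](c4ccc(OC)c(OC)c4)[C@@H]3CO)cc1OC | intermediate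
11 | (3R,3aS,6R,6aS)-3,6-bis(3,4-dimethoxyphenyl)-3,4,6,6a-tetrahydro-1H-furo[3,4-c]furan-3a-ol | COc1ccc([C@H]2OC[C@H]3[C@H](c4ccc(OC)c(OC)c4)OC[C@]23O)cc1OC | target

Total step count: 6. Longest linear sequence: 6 (1 → 3 → 4 → 6 → 8 → 9 → 11).

**Steps most likely to fail**

**Step 6.** Oxygen may be delivered to the sterically open face if the direction by the hydroxyl is lost. After ionisation, semipinacol ring enlargement or capture of the cation by TBHP may also outrun closure of the strained ring.
- The fallback sets out from 9 and comes back at 11. It avoids any cation.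
- Thiyl-radical equilibration (PhSSPh cat., hν, toluene) should turn 9 into the less crowded [(2R,3S,4Z)-4-(3,4-dimethoxybenzylidene)-2-(3,4-dimethoxyphenyl)tetrahydrofuran-3-yl]methanol F1.
- OsO4·TMEDA (1 equiv, CH2Cl2, −78 °C, then aq. Na2SO3) is a hydrogen-bond-directed syn-dihydroxylation. It adds both oxygens from the CH2OH face and gives (3S,4S,5R)-5-(3,4-dimethoxyphenyl)-3-[(R)-(3,4-dimethoxyphenyl)(hydroxy)methyl]-4-(hydroxymethyl)tetrahydrofuran-3-ol F2, in which C3a and C3 are already correct.
- TsCl in pyridine at 0 °C takes the only primary hydroxyl and gives the primary tosylate of this triol F3.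
- NaH in THF closes ring A by a 5-exo-tet Williamson displacement at C1 with retention at every stereocentre. Trans-fused 3-oxabicyclo[3.3.0]octanes are known to form in this mode.

**Step 2.** The rate difference between the enantiomers may be too small, which would erode the enantiomeric purity of the epoxy alcohol.
- The fallback sets out from 3 and comes back at 4.
- Candida antarctica lipase B with vinyl acetate acylates the R alcohol to (R)-1-(3,4-dimethoxyphenyl)prop-2-en-1-yl acetate F4, which is separated from the S alcohol.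
- K2CO3 in MeOH frees (R)-1-(3,4-dimethoxyphenyl)prop-2-en-1-ol F5.
- The single enantiomer is epoxidised under matched Sharpless conditions (Ti(OiPr)4, L-(+)-DIPT, TBHP) to 4.

**Step 5.** The β-titanoxy radical may be reduced before it cyclises, with β-elimination (deoxygenation) as the result, or the trans selectivity at C6/C6a may be poor.
- The fallback sets out from 3 (through F5) and comes back at 11. It replaces the radical closure by an organopalladium one.
- NaH and 5 give (R)-1,2-dimethoxy-4-[1-(prop-2-yn-1-yloxy)prop-2-en-1-yl]benzene F6.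
- Sonogashira coupling with 7 gives the 1,6-enyne (R)-4-{3-[1-(3,4-dimethoxyphenyl)prop-2-en-1-yloxy]prop-1-yn-1-yl}-1,2-dimethoxybenzene F7.
- Pd(OAc)2 (5 mol %), B2pin2 and MeOH in toluene at 50 °C effect a borylative enyne cyclisation: syn-hydropalladation of the alkyne, 5-exo carbopalladation of the vinyl group, then C–B bond formation. This gives the pinacol boronate (2R,3R,4Z)-4-(3,4-dimethoxybenzylidene)-2-(3,4-dimethoxyphenyl)-3-[(pinacolboryl)methyl]tetrahydrofuran F8.
- NaBO3·4H2O in THF/H2O oxidises F8 to F1, which takes the place of 9 in step 6.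

**Further compounds**
F1 | step 6 | [(2R,3S,4Z)-4-(3,4-dimethoxybenzylidene)-2-(3,4-dimethoxyphenyl)tetrahydrofuran-3-yl]methanol | COc1ccc(/C=C2\CO[C@@H](c3ccc(OC)c(OC)c3)[C@@H]2CO)cc1OC
F2 | step 6 | (3S,4S,5R)-5-(3,4-dimethoxyphenyl)-3-[(R)-(3,4-dimethoxyphenyl)(hydroxy)methyl]-4-(hydroxymethyl)tetrahydrofuran-3-ol | COc1ccc([C@@H](O)[C@@]2(O)CO[C@@H](c3ccc(OC)c(OC)c3)[C@@H]2CO)cc1OC
F3 | step 6 | primary p-toluenesulfonate of F2 | COc1ccc([C@@H](O)[C@@]2(O)CO[C@@H](c3ccc(OC)c(OC)c3)[C@@H]2COS(=O)(=O)c4ccc(C)cc4)cc1OC
F4 | step 2 | (R)-1-(3,4-dimethoxyphenyl)prop-2-en-1-yl acetate | C=C[C@@H](OC(C)=O)c1ccc(OC)c(OC)c1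
F5 | step 2 | (R)-1-(3,4-dimethoxyphenyl)prop-2-en-1-ol | C=C[C@@H](O)c1ccc(OC)c(OC)c1
F6 | step 5 | (R)-1,2-dimethoxy-4-[1-(prop-2-yn-1-yloxy)prop-2-en-1-yl]benzene | C=C[C@@H](OCC#C)c1ccc(OC)c(OC)c1
F7 | step 5 | (R)-4-{3-[1-(3,4-dimethoxyphenyl)prop-2-en-1-yloxy]prop-1-yn-1-yl}-1,2-dimethoxybenzene | C=C[C@@H](OCC#Cc1ccc(OC)c(OC)c1)c2ccc(OC)c(OC)c2
F8 | step 5 | (2R,3R,4Z)-4-(3,4-dimethoxybenzylidene)-2-(3,4-dimethoxyphenyl)-3-[(4,4,5,5-tetramethyl-1,3,2-dioxaborolan-2-yl)methyl]tetrahydrofuran | COc1ccc(/C=C2\CO[C@@H](c3ccc(OC)c(OC)c3)[C@@H]2CB4OC(C)(C)C(C)(C)O4)cc1OC
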